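The last two readings of Z in the delta run, 23.5 % and 22.7 %, lie 0.8 percentage points apart with a scatter of 0.5 points on each, and that flat stretch is where my reckoning starts.

all flasks: L 0.050 M

|  | X | remark | time |
|---|---|---|---|
| theta | 1.5 equiv | run made earlier |  |
| delta | 2.2 equiv | run made earlier |  |
| maple | 3.00 equiv |  | 2.0 h |
| cedar | 2.00 equiv |  | 2.0 h |

| run | time / min | Z / % | L / % |
|---|---|---|---|
| theta | 20.0 | 12.4 | 84.3 |
| theta | 40.0 | 17.7 | 74.3 |
| theta | 60.0 | 21.4 | 66.9 |
| theta | 80.0 | 22.6 | 64.0 |
| delta | 20.0 | 16.8 | 77.9 |
| delta | 40.0 | 21.6 | 64.6 |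
| delta | 60.0 | 23.5 | 56.1 |
| delta | 80.0 | 22.7 | 51.8 |

(readings scatter by 0.5 percentage points)

- which of these holds the largest part of the L at the end of maple (Z / D / L)
- which of these holds the largest part of the L at the end of cedar (Z / D / L)
- Z at the end of cedar, in percent of the L charged

- for Q the E are counted in
- steps thought possible: L + X <-> Q + Z; Z + X <-> Q + D; Q + X <-> E

Two chemists dispute these flasks. The first goes by the charge: at 20.0 min, delta holds 1.35 times the Z of theta with 1.47 times the X. He scales the last Z of delta by X and gets 20.6 % for cedar and 31.0 % for maple. His rule has its region at high L, as in those first readings, with L at 84.3 % and 77.9 %.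

The second, whose side I take, goes by L. Theta at 80.0 min and delta at 40.0 min differ in X and clock, yet L reads 64.0 % and 64.6 %, and Z reads 22.6 % and 21.6 %. Each forward step uses one X, so X and the clock divide out of the ratio of the two rates, and anything E takes from X moves the clock, not the curve. One number remains, the selectivity factor s, the second exchange's rate constant over the first's. Where Z stops rising, making equals using, so s = L/Z there. The last two delta readings cannot show where that top lies; they give L/Z of 2.39 and 2.28, so I take their mean, s = 2.33, as a reading. In fractions of the charge, Z = (L − L^s)/(s − 1).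

I expect cedar near delta's last L. Its logarithm is −0.286, times s is −0.667, so L^s is 0.215 and Z is 22.7 %. L and D cross near 38.7 %, so L leads in cedar. Scaling log L by X puts maple at 37.3 %, below that crossing, so D leads there, with Z at 20.4 %, less than in cedar.

The forecast gave D for maple, L for cedar and Z of 22 % (19.5 % to 24.5 %), expecting that “the system stalls gradually”.

The flasks give Z of 22.9 % beside L of 48.4 % in cedar, and in maple Z of 19.6 % with D of 47.7 % over L of 32.6 %. Z in maple, with more X, stands lower than Z in cedar, so the second chemist wins.

    L + X ⇌ Q + Z (K = 0.250, k = 0.00210 /M/s)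
    Z + X ⇌ Q + D (K = 1.10, k = 0.00470 /M/s)
    Q + X ⇌ E, settled at all times (K = 1100 /M)

In cedar at 2.00 h, the forward rate of the first exchange stands at 0.95 of the second's, and L/(sZ) from the simulated amounts gives 0.906, so Z sits near its top, made net at 0.886 of its using against 1.79 at 0.478 h. In the neighbour flask with 0.500 equiv of X, L stands at 82.8 %, where the curve gives 13.8 % and the flask holds Z of 13.9 %.

(All runs are calculated from invented constants; the scatter is artificial.)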